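**Retrosynthetic overview**
1. Target 24 comes from keto lactone 19 by C9 ketone reduction, C9 angeloylation and acetal hydrolysis (C3 aldehyde).
2. The γ-lactone is the only ring made. Its C8–O bond closes by α-oxylactonisation of the C9 ketone with the C12 acid, which comes from carvone's own isopropenyl group.
3. The C10 quaternary centre comes from a C10–C1 bond made by light-driven radical-chain vinylation of a regiodefined enolate with vinyl bromide (key step).
4. The C5–C4 bond comes from C6-alkoxide-directed 1,4-addition of an acrolein-acetal alkenyl Grignard reagent to trans-4-hydroxycarvone. The C6–O bond comes from singlet-oxygen [4+2] addition to the extended silyl dienol ether of (R)-carvone.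
5. Ring order: the cyclohexane (with C7) is bought as (R)-carvone and the lactone is closed in step 8. Stereocentres are relayed C7 → C6 → C5 → C10 → C8 → C9.

Numbering and faces: elemane numbering of the target is used throughout (ring C5–C10; C14 methyl and C1=C2 vinyl on C10; C4(=C15)–C3 on C5; C11(=C13)–C12 on C7). β is the ring face carrying the C7 side chain; α is the other face.
Assumption: 2-bromo-3,3-diethoxyprop-1-ene (7), bromoethene (12, THF solution) and angelic acid (21) are bought.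

**Step 1**
Reactants: 1 (R)-carvone
Product: 2 trimethyl{[(5S)-2-methyl-5-(prop-1-en-2-yl)cyclohexa-1,3-dien-1-yl]oxy}silane
Conditions: KOtBu (1.15 equiv), THF, 0 °C, 45 min; Me3SiCl (1.3 equiv), −78 → 20 °C; pentane, filtration
Reagents that add atoms: chlorotrimethylsilane C[Si](C)(C)Cl
Why: Thermodynamic γ-deprotonation gives the extended (linear) dienolate, which is O-silylated (silyl dienol ether formation) without touching the C7 stereocentre.

**Step 2**
Reactants: 2 trimethyl{[(5S)-2-methyl-5-(prop-1-en-2-yl)cyclohexa-1,3-dien-1-yl]oxy}silane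
Product: 6 (4S,5R)-4-hydroxy-2-methyl-5-(prop-1-en-2-yl)cyclohex-2-en-1-one (trans-4-hydroxycarvone), via endoperoxide 3 (not isolated), via silylperoxy enone 4 (not isolated), via silyl ether 5 (not isolated)
Conditions: O2, tetraphenylporphyrin (0.5 mol%), white LEDs, CH2Cl2, −78 °C; PPh3 (1.1 equiv), −78 → 20 °C; citric acid, THF/H2O
Reagents that add atoms: dioxygen O=O
Why: Dye-sensitised photooxygenation, a [4+2] cycloaddition of singlet oxygen to the silyloxy diene, occurs on the face anti to the C7 isopropenyl group, and silyl shift plus phosphine reduction then leave the C6 hydroxyl α (trans to C7).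

**Step 3**
Reactants: 6 (4S,5R)-4-hydroxy-2-methyl-5-(prop-1-en-2-yl)cyclohex-2-en-1-one; 7 2-bromo-3,3-diethoxyprop-1-ene
Product: 11 {[(3R,4R,5R)-3-(3,3-diethoxyprop-1-en-2-yl)-2-methyl-5-(prop-1-en-2-yl)cyclohex-1-ene-1,4-diyl]bis(oxy)}bis(trimethylsilane), via alkenyllithium 8 (not isolated), via alkenylmagnesium bromide 9 (not isolated), via bis(bromomagnesium) enolate alkoxide 10 (not isolated)
Conditions: 7 (2.4 equiv), t-BuLi (4.8 equiv), THF, −78 °C; MgBr2·OEt2 (2.5 equiv), −78 °C; 6, −78 → −20 °C; Me3SiCl (4 equiv), Et3N, DMPU, −78 → 0 °C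
Reagents that add atoms: chlorotrimethylsilane C[Si](C)(C)Cl
Why: Alkoxide-directed (ligand-assisted) 1,4-addition of a Grignard reagent delivers the alkenyl group to C5 on the face of the C6 magnesium alkoxide (α), which is also anti to the C7 isopropenyl group, and O-silylation traps the enolate regiospecifically.

**Step 4**
Reactants: 11 {[(3R,4R,5R)-3-(3,3-diethoxyprop-1-en-2-yl)-2-methyl-5-(prop-1-en-2-yl)cyclohex-1-ene-1,4-diyl]bis(oxy)}bis(trimethylsilane); 12 bromoethene
Product: 14 (2S,3S,4R,5R)-3-(3,3-diethoxyprop-1-en-2-yl)-2-ethenyl-4-hydroxy-2-methyl-5-(prop-1-en-2-yl)cyclohexan-1-one, via dipotassium enolate alkoxide 13 (not isolated)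
Conditions: KOtBu (2.1 equiv), THF, −78 → −40 °C; liquid NH3; 12 (4 equiv); 350–370 nm light, −40 °C, 2 h; NH4Cl
Reagents that add atoms: none
Why: Proposed new method: photostimulated radical-chain (SRN1-type) α-vinylation of a fully substituted potassium enolate, in which the photoexcited enolate transfers an electron to vinyl bromide, the vinyl σ-radical left after bromide loss couples with C10 on the β face (anti to the C5 side chain, giving vinyl β and CH3 α) and the ketyl radical anion passes its electron to the next vinyl bromide; the closest known reaction type is the photostimulated SRN1 arylation and vinylation of simple unhindered ketone enolates in liquid ammonia, not yet shown for a tetrasubstituted functionalised enolate that creates an all-carbon quaternary stereocentre.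

**Step 5**
Reactants: 14 (2S,3S,4R,5R)-3-(3,3-diethoxyprop-1-en-2-yl)-2-ethenyl-4-hydroxy-2-methyl-5-(prop-1-en-2-yl)cyclohexan-1-one
Product: 15 (1R,2S,3S,6R)-2-(3,3-diethoxyprop-1-en-2-yl)-3-ethenyl-3-methyl-4-oxo-6-(prop-1-en-2-yl)cyclohexyl acetate
Conditions: Ac2O (2 equiv), DMAP (0.1 equiv), pyridine, CH2Cl2, 0 → 20 °C
Reagents that add atoms: acetic anhydride CC(=O)OC(C)=O
Why: DMAP-catalysed acetylation installs the final C6 acetate with retention, and no other hydroxyl is present.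

**Step 6**
Reactants: 15 (1R,2S,3S,6R)-2-(3,3-diethoxyprop-1-en-2-yl)-3-ethenyl-3-methyl-4-oxo-6-(prop-1-en-2-yl)cyclohexyl acetate
Product: 16 (1R,2S,3S,6R)-2-(3,3-diethoxyprop-1-en-2-yl)-3-ethenyl-6-(3-hydroxyprop-1-en-2-yl)-3-methyl-4-oxocyclohexyl acetate
Conditions: SeO2 (0.3 equiv), t-BuOOH (3 equiv, in decane), CH2Cl2, 20 °C
Reagents that add atoms: selenium dioxide O=[Se]=O; tert-butyl hydroperoxide CC(C)(C)OO
Why: Catalytic SeO2 allylic hydroxylation (ene reaction then [2,3]-shift) attacks the C7 isopropenyl group, the only alkene with an allylic CH3, and no stereocentre is touched.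

**Step 7**
Reactants: 16 (1R,2S,3S,6R)-2-(3,3-diethoxyprop-1-en-2-yl)-3-ethenyl-6-(3-hydroxyprop-1-en-2-yl)-3-methyl-4-oxocyclohexyl acetate
Product: 17 2-[(1R,2R,3S,4S)-2-acetoxy-3-(3,3-diethoxyprop-1-en-2-yl)-4-ethenyl-4-methyl-5-oxocyclohexyl]prop-2-enoic acid
Conditions: TEMPO (0.1 equiv), NaClO2 (2 equiv), NaOCl (0.02 equiv), MeCN/phosphate buffer pH 6.7, 35 °C
Reagents that add atoms: sodium chlorite [Na+].[O-]Cl=O
Why: TEMPO/chlorite oxidation of the primary allylic alcohol to the acrylic acid runs near neutral pH, so the diethyl acetal, the acetate and the stereocentres are kept.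

**Step 8**
Reactants: 17 2-[(1R,2R,3S,4S)-2-acetoxy-3-(3,3-diethoxyprop-1-en-2-yl)-4-ethenyl-4-methyl-5-oxocyclohexyl]prop-2-enoic acid
Product: 19 (3aR,4S,5S,6S,7aR)-5-(3,3-diethoxyprop-1-en-2-yl)-6-ethenyl-6-methyl-3-methylidene-2,7-dioxooctahydro-1-benzofuran-4-yl acetate, via C8-iodo ketone 18 (not isolated)
Conditions: Bu4NI (0.2 equiv), t-BuOOH (2 equiv, in decane), EtOAc, 50 °C
Reagents that add atoms: none
Why: Hypoiodite-catalysed α-oxyacylation (oxylactonisation) of the ketone iodinates C8, the only enolisable position, trans to the C7 side chain, and intramolecular SN2 by the carboxylate with inversion closes the cis-fused lactone (C8–O β).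

**Step 9**
Reactants: 19 (3aR,4S,5S,6S,7aR)-5-(3,3-diethoxyprop-1-en-2-yl)-6-ethenyl-6-methyl-3-methylidene-2,7-dioxooctahydro-1-benzofuran-4-yl acetate
Product: 20 (3aR,4S,5R,6S,7S,7aR)-5-(3,3-diethoxyprop-1-en-2-yl)-6-ethenyl-7-hydroxy-6-methyl-3-methylidene-2-oxooctahydro-1-benzofuran-4-yl acetate
Conditions: NaBH4 (1.5 equiv), CeCl3·7H2O (1.2 equiv), MeOH/THF, −78 °C
Reagents that add atoms: none
Why: Luche reduction is 1,2-selective and spares the α-methylene lactone, and hydride attacks C9 from the α face, anti to the C8–O bond and away from the β-vinyl group, to give the 9β-alcohol.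

**Step 10**
Reactants: 20 (3aR,4S,5R,6S,7S,7aR)-5-(3,3-diethoxyprop-1-en-2-yl)-6-ethenyl-7-hydroxy-6-methyl-3-methylidene-2-oxooctahydro-1-benzofuran-4-yl acetate; 21 angelic acid [(2Z)-2-methylbut-2-enoic acid]
Product: 23 (3aR,4S,5R,6S,7S,7aR)-4-acetoxy-5-(3,3-diethoxyprop-1-en-2-yl)-6-ethenyl-6-methyl-3-methylidene-2-oxooctahydro-1-benzofuran-7-yl (2Z)-2-methylbut-2-enoate, via mixed anhydride 22 (not isolated)
Conditions: 21 (3 equiv), 2,4,6-trichlorobenzoyl chloride (3 equiv), Et3N (3.3 equiv), toluene, 20 °C; then 20, toluene, 80 °C, no DMAP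
Reagents that add atoms: none
Why: Yamaguchi-type mixed-anhydride esterification without DMAP acylates the hindered 9β-hydroxyl while keeping the Z (angelate) geometry, and no stereocentre is touched.

**Step 11**
Reactants: 23 (3aR,4S,5R,6S,7S,7aR)-4-acetoxy-5-(3,3-diethoxyprop-1-en-2-yl)-6-ethenyl-6-methyl-3-methylidene-2-oxooctahydro-1-benzofuran-7-yl (2Z)-2-methylbut-2-enoate
Product: 24 (3aR,4S,5R,6S,7S,7aR)-4-acetoxy-6-ethenyl-6-methyl-3-methylidene-2-oxo-5-(3-oxoprop-1-en-2-yl)octahydro-1-benzofuran-7-yl (2Z)-2-methylbut-2-enoate (CNP0252310.2)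
Conditions: pyridinium p-toluenesulfonate (0.2 equiv), acetone/H2O 9:1, 40 °C
Reagents that add atoms: water O
Why: Mild acid-catalysed acetal hydrolysis frees the conjugated C3 aldehyde without affecting the esters, the lactone or any stereocentre.

**Compound list**
1 | (R)-carvone [(5R)-2-methyl-5-(prop-1-en-2-yl)cyclohex-2-en-1-one] | CC1=CC[C@H](CC1=O)C(C)=C | starting material
2 | trimethyl{[(5S)-2-methyl-5-(prop-1-en-2-yl)cyclohexa-1,3-dien-1-yl]oxy}silane | CC1=C(O[Si](C)(C)C)C[C@H](C(C)=C)C=C1 | intermediate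
3 | 6-methyl-8-(prop-1-en-2-yl)-1-(trimethylsilyloxy)-2,3-dioxabicyclo[2.2.2]oct-5-ene (peroxide bridge on the α face, isopropenyl pointing away from it) | CC1=C[C@@H]2OO[C@@]1(O[Si](C)(C)C)C[C@@H]2C(C)=C | intermediate
4 | (4S,5R)-2-methyl-5-(prop-1-en-2-yl)-4-(trimethylsilylperoxy)cyclohex-2-en-1-one | CC1=C[C@H](OO[Si](C)(C)C)[C@@H](C(C)=C)CC1=O | intermediate
5 | (4S,5R)-2-methyl-5-(prop-1-en-2-yl)-4-(trimethylsilyloxy)cyclohex-2-en-1-one | CC1=C[C@H](O[Si](C)(C)C)[C@@H](C(C)=C)CC1=O | intermediate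
6 | (4S,5R)-4-hydroxy-2-methyl-5-(prop-1-en-2-yl)cyclohex-2-en-1-one (trans-4-hydroxycarvone) | CC1=C[C@H](O)[C@@H](C(C)=C)CC1=O | intermediate
7 | 2-bromo-3,3-diethoxyprop-1-ene (2-bromoacrolein diethyl acetal) | C=C(Br)C(OCC)OCC | starting material
8 | (3,3-diethoxyprop-1-en-2-yl)lithium | C=C([Li])C(OCC)OCC | intermediate
9 | (3,3-diethoxyprop-1-en-2-yl)magnesium bromide | C=C([Mg]Br)C(OCC)OCC | intermediate
10 | bis(bromomagnesium) C9-enolate C6-alkoxide of the 1,4-adduct (C5 side chain α, C6–O α, C7 isopropenyl β) | CC1=C(O[Mg]Br)C[C@H](C(C)=C)[C@@H](O[Mg]Br)[C@H]1C(=C)C(OCC)OCC | intermediate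
11 | {[(3R,4R,5R)-3-(3,3-diethoxyprop-1-en-2-yl)-2-methyl-5-(prop-1-en-2-yl)cyclohex-1-ene-1,4-diyl]bis(oxy)}bis(trimethylsilane) | CC1=C(O[Si](C)(C)C)C[C@H](C(C)=C)[C@@H](O[Si](C)(C)C)[C@H]1C(=C)C(OCC)OCC | intermediate
12 | bromoethene (vinyl bromide) | C=CBr | starting material
13 | dipotassium C9-enolate C6-alkoxide derived from 11 | CC1=C([O-])C[C@H](C(C)=C)[C@@H]([O-])[C@H]1C(=C)C(OCC)OCC.[K+].[K+] | intermediate
14 | (2S,3S,4R,5R)-3-(3,3-diethoxyprop-1-en-2-yl)-2-ethenyl-4-hydroxy-2-methyl-5-(prop-1-en-2-yl)cyclohexan-1-one | C=C[C@]1(C)C(=O)C[C@H](C(C)=C)[C@@H](O)[C@H]1C(=C)C(OCC)OCC | intermediate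
15 | (1R,2S,3S,6R)-2-(3,3-diethoxyprop-1-en-2-yl)-3-ethenyl-3-methyl-4-oxo-6-(prop-1-en-2-yl)cyclohexyl acetate | C=C[C@]1(C)C(=O)C[C@H](C(C)=C)[C@@H](OC(C)=O)[C@H]1C(=C)C(OCC)OCC | intermediate
16 | (1R,2S,3S,6R)-2-(3,3-diethoxyprop-1-en-2-yl)-3-ethenyl-6-(3-hydroxyprop-1-en-2-yl)-3-methyl-4-oxocyclohexyl acetate | C=C[C@]1(C)C(=O)C[C@H](C(=C)CO)[C@@H](OC(C)=O)[C@H]1C(=C)C(OCC)OCC | intermediate
17 | 2-[(1R,2R,3S,4S)-2-acetoxy-3-(3,3-diethoxyprop-1-en-2-yl)-4-ethenyl-4-methyl-5-oxocyclohexyl]prop-2-enoic acid | C=C[C@]1(C)C(=O)C[C@H](C(=C)C(=O)O)[C@@H](OC(C)=O)[C@H]1C(=C)C(OCC)OCC | intermediate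
18 | C8-iodo derivative of 17 (iodine α, trans to the C7 side chain) | C=C[C@]1(C)C(=O)[C@@H](I)[C@H](C(=C)C(=O)O)[C@@H](OC(C)=O)[C@H]1C(=C)C(OCC)OCC | intermediate
19 | (3aR,4S,5S,6S,7aR)-5-(3,3-diethoxyprop-1-en-2-yl)-6-ethenyl-6-methyl-3-methylidene-2,7-dioxooctahydro-1-benzofuran-4-yl acetate | C=C[C@]1(C)C(=O)[C@@H]2OC(=O)C(=C)[C@@H]2[C@@H](OC(C)=O)[C@H]1C(=C)C(OCC)OCC | intermediate
20 | (3aR,4S,5R,6S,7S,7aR)-5-(3,3-diethoxyprop-1-en-2-yl)-6-ethenyl-7-hydroxy-6-methyl-3-methylidene-2-oxooctahydro-1-benzofuran-4-yl acetate | C=C[C@]1(C)[C@H](O)[C@@H]2OC(=O)C(=C)[C@@H]2[C@@H](OC(C)=O)[C@H]1C(=C)C(OCC)OCC | intermediate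
21 | angelic acid [(2Z)-2-methylbut-2-enoic acid] | C/C=C(/C)C(=O)O | starting material
22 | (2Z)-2-methylbut-2-enoic 2,4,6-trichlorobenzoic anhydride | C/C=C(/C)C(=O)OC(=O)c1c(Cl)cc(Cl)cc1Cl | intermediate
23 | (3aR,4S,5R,6S,7S,7aR)-4-acetoxy-5-(3,3-diethoxyprop-1-en-2-yl)-6-ethenyl-6-methyl-3-methylidene-2-oxooctahydro-1-benzofuran-7-yl (2Z)-2-methylbut-2-enoate | C=C[C@]1(C)[C@H](OC(=O)/C(C)=C\C)[C@@H]2OC(=O)C(=C)[C@@H]2[C@@H](OC(C)=O)[C@H]1C(=C)C(OCC)OCC | intermediate
24 | (3aR,4S,5R,6S,7S,7aR)-4-acetoxy-6-ethenyl-6-methyl-3-methylidene-2-oxo-5-(3-oxoprop-1-en-2-yl)octahydro-1-benzofuran-7-yl (2Z)-2-methylbut-2-enoate (CNP0252310.2) | C=C[C@]1(C)[C@H](OC(=O)/C(C)=C\C)[C@@H]2OC(=O)C(=C)[C@@H]2[C@@H](OC(C)=O)[C@H]1C(=C)C=O | target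

**Totals**
Total step count: 11. Longest linear sequence: 11 steps (1 → 24).

**Steps most likely to fail**
The photostimulated vinylation of step 4 (the proposed new method) is the most likely to fail. The vinyl radical may abstract hydrogen or the chain may be short at the hindered C10. The fallback uses known chemistry and sets out from 11. KOtBu (THF, −78 °C) gives 13 as before, and Michael addition to phenyl vinyl sulfoxide (−78 → 0 °C, NH4Cl quench) gives the 2-(phenylsulfinyl)ethyl ketone F3, formed anti to the C5 side chain. Sulfoxide syn-elimination (toluene, NaHCO3, 110 °C) then converts F3 into the vinyl ketone, and the route is rejoined at 14.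

The directed conjugate addition of step 3 is the second risk. The reagent may add 1,2 or lose ethoxide before it adds. The fallback sets out from 6 and 7. Bromide 7 is converted (t-BuLi, THF, −78 °C; 2-isopropoxy-4,4,5,5-tetramethyl-1,3,2-dioxaborolane) into the alkenyl pinacol boronate F1. F1 is added to 6 under [Rh(cod)OH]2 catalysis (dioxane/H2O, KOH, 50 °C), anti to the C7 isopropenyl group as with carvone itself, to give the hydroxy ketone F2 (C10 epimers). Equilibrating silylation (Me3SiCl, Et3N, DMF, 80 °C) gives the more substituted enol ether, and the route is rejoined at 11.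

The oxylactonisation of step 8 is the third risk. The hypoiodite may attack the alkenes, or the hindered ketone may enolise too slowly. The fallback sets out from 17. Pyrrolidone hydrotribromide (THF, 0 °C) brominates only the ketone α-carbon, trans to the C7 side chain, to give the bromo keto acid F4. KHCO3 in DMF at 20 °C closes the cis-lactone by intramolecular carboxylate displacement with inversion, and the route is rejoined at 19.

**Further compounds**
F1 | step 3 | 2-(3,3-diethoxyprop-1-en-2-yl)-4,4,5,5-tetramethyl-1,3,2-dioxaborolane | C=C(B1OC(C)(C)C(C)(C)O1)C(OCC)OCC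
F2 | step 3 | (3R,4R,5R)-3-(3,3-diethoxyprop-1-en-2-yl)-4-hydroxy-2-methyl-5-(prop-1-en-2-yl)cyclohexan-1-one (C10 epimers) | CC1C(=O)C[C@H](C(C)=C)[C@@H](O)[C@H]1C(=C)C(OCC)OCC
F3 | step 4 | (2S,3S,4R,5R)-3-(3,3-diethoxyprop-1-en-2-yl)-4-hydroxy-2-methyl-2-[2-(phenylsulfinyl)ethyl]-5-(prop-1-en-2-yl)cyclohexan-1-one (sulfoxide epimers) | O=S(c1ccccc1)CC[C@]1(C)C(=O)C[C@H](C(C)=C)[C@@H](O)[C@H]1C(=C)C(OCC)OCC
F4 | step 8 | C8-bromo derivative of 17 (bromine α, trans to the C7 side chain) | C=C[C@]1(C)C(=O)[C@@H](Br)[C@H](C(=C)C(=O)O)[C@@H](OC(C)=O)[C@H]1C(=C)C(OCC)OCC
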